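## Structural features

The target is a flavanone: an aromatic ring A (C4a to C8a) fused to a dihydropyranone ring C (O1, C2, C3, C4=O), with ring B attached at C2. Ring A carries free hydroxyls at C5 and C7, so together with O1 it is a phloroglucinol unit acylated at C4a. Ring B is a 4-hydroxy-3-methoxyphenyl group with a 3-methylbut-2-enyl (prenyl) chain at C5′, ortho to the free hydroxyl. C2 is the only stereocentre (S, confirmed from the SMILES); it is benzylic, bears the ring oxygen and lies β to the C4 carbonyl, so it has no stereogenic neighbour. It can be lost in two ways: base opens ring C by retro-oxa-Michael reaction to the achiral chalcone, and ionisation of C2–O1 is assisted by the para oxygen of ring B. The fragile groups are the prenyl olefin (hydrogenation, strong acid, cyclisation onto the 4′-hydroxyl), the electron-rich phenols and the β-aryloxy ketone. The real difficulty is fixing C2 in one absolute sense and keeping it while an acylphloroglucinol with one differentiated oxygen is assembled beside the prenyl group. The key step exploits the fact that C4a (bearing the C4 acyl carbon) and C8a (bearing O1) are neighbours on ring A, with the C5 oxygen on the other side of C4a and the C7 oxygen para to it. That pattern is what an aryne oxygenated at its 3- and 5-positions delivers on inserting into the acyl–oxygen bond of a carboxylate.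

## Logic of the disconnections

25 to 24: no skeletal bond is cut; the three phenols are masked as one class of acid-labile acetal. This is chosen because base would open ring C and hydrogen or strong Lewis acids would attack the prenyl group. The gain is a compound without acidic OH. The demand is a final acid step mild enough not to add the 4′-hydroxyl across the olefin.

24 to 23: the O1–C2 bond is cut. Ring C opens to a phenol and a secondary benzylic carbinol, which turns the stereocentre into an aldol-type centre. The forward closure must be a clean SN2 displacement with inversion, so 23 must be 3R, and ionisation and dehydration must be suppressed.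

23 to 22: only the O–Si bond is cut. The carbinol is carried as a silyl ether so that it cannot add to the aryne or undergo retro-aldol cleavage. The demand is desilylation without base.

22 to 13 and 19 (through 20 and 21): C4a–C4 and C8a–O are cut together. Ring A becomes a symmetrical-core silyl triflate and the chiral part a simple β-silyloxy acid, so the synthesis becomes convergent. The forward step must add oxygen to the aryne carbon remote from the flanking acetal oxygen, transfer the acyl group faster than the aryl anion is protonated, and leave the carbinol centre alone.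

19 to 16, 15 and 14: the C–Si and O–S bonds, then C–Br, then two acetal O–C bonds are cut. This reduces the aryne precursor to a symmetrical triol. The demands are bromination ortho to the one free hydroxyl and differentiation of one of three equivalent hydroxyls.

13 to 11, 10, then 7 and 8: the O–Si bond, the auxiliary ester C–O bond and the C2–C3 bond (flavanone numbering) are cut. The chiral acid reduces to an aromatic aldehyde and a chiral acetate equivalent. The aldol must give the R carbinol.

7 to 6, 5, 4, then 1 and 2 (through 3): the acetal O–C bond, the C5′–prenyl bond and the aryl O–C(tertiary) bond are cut. The prenyl group is traced to a tertiary propargyl ether of a cheap phenol. The rearrangement must go to the only free ortho position and the tertiary ether must form without C-alkylation.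

## Other disconnections considered

Alternative 1: The cut is through C2–C3 and O1–C8a, with ring A held at the dihydrophloroglucinol oxidation level.
- Forward step: the silyl-protected aldehyde A2 and the ring-fused 2-(1-silyloxyvinyl) enone A1 would combine under a Ti(O-i-Pr)4/BINOL catalyst (tetravalent titanium). Acidic work-up with loss of methanol would close the bicyclic dione A3; desilylation at C7 and oxidation would then aromatise ring A.
- In favour: C2 is set by the catalyst in the ring-forming event, so no carbinol is protected, activated or inverted. Ring C and two bonds arise in one operation, and A2 is one silylation from 6.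
- Against: A1 is a cross-conjugated diene whose oxygen-bearing terminus is fully substituted and part of a ring. Such dienes tend to react by a stepwise aldol-type path, for which facial control by this catalyst is not established. Ring A must later be oxidised beside the prenyl olefin and ring B, and the vinylogous acid formed on the way can open ring C and endanger C2. A1 also needs regioselective C-acylation and O-methylation of a reduced phloroglucinol.
- Comparison: on stereochemical economy alternative 1 is the better plan, and in step count it is at least the equal of the chosen route. Structurally the chosen route is stronger because ring A enters already aromatic with all three oxygens in place. Mechanistically its two-bond step is controlled by the substrate, whereas A3 depends on catalyst control and a late oxidation that are both open.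

Alternative 2: The cut takes C4 back to carbon monoxide and severs C4a–C4, C4–C3 and O1–C2 at the flavone level.
- Forward step: the iodophenol A4, carbon monoxide and the aryl acetylene A5 would be joined by PdCl2(PPh3)2 (a divalent palladium precatalyst) in diethylamine to the flavone A6. Its C2=C3 bond must then be reduced enantioselectively.
- In favour: three components and three bonds in one step, a robust achiral intermediate, no benzylic substitution and no carbinol protection. A5 is one alkyne homologation from 7 and A4 is the iodo analogue of 16. On step economy and convergence this is the better plan.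
- Against: the only stereocentre then rests on asymmetric conjugate reduction of a 5,7-dialkoxyflavone, a weak acceptor. Hydrogenation catalysts would also threaten the prenyl olefin and the C4 carbonyl, hydride-transfer variants pass through an enolate from which ring C can open, and 5-exo closure to the aurone competes in the carbonylative step.
- Comparison: structurally the two plans are equal in how ring A is defined (an ortho-halogenated phloroglucinol diether in both). The chosen plan is longer, but each stereochemical event in it has a predictable sense, while the reduction of A6 would have to be developed on this substitution pattern.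

Alternative 3: The cut is the single bond C2–C3; O1–C2 is already present in an acetal.
- Forward step: the enol acetal A7, reachable by carbonyl methylenation of the corresponding benzodioxinone, would be ionised at C2–O3 by a chiral Brønsted acid (Me2AlCl for racemic material). The enolate carbon would then add to the oxocarbenium carbon and close ring C as the tris-silyl ether A8.
- In favour: ring C closes by C–C bond formation, so the electron-rich ring B, a liability in the SN2 closure of the chosen plan, becomes an asset by stabilising the cation. The sequence is short and needs no separate chiral fragment; on step count it is the better plan, and for racemic material it is at least the equal of the chosen route.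
- Against: the intermediate is an achiral ion pair and the acetal configuration is erased. The S configuration would have to be imposed by the counter-anion on a 6-endo recombination, which is a demanding form of control. The aryl silyl ethers and the olefin must survive the acid, the product can racemise under the same acid by reopening, and methylenation next to the 5-silyloxy group is hindered.
- Comparison: structurally both plans start from simple phloroglucinol and vanillin derivatives. Mechanistically the chosen plan takes its stereochemistry from a diastereoselective aldol and stereospecific later steps, which is the more secure basis for a single enantiomer.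

Key step: step 11

Remark: the stereocentre is read as 2S, which requires the R carbinol in 13, 22 and 23 because the closure in step 13 inverts it; (R)-HYTRA (8) is taken as a purchased chiral acetate equivalent; Ar = 3-methoxy-4-(methoxymethoxy)-5-(3-methylbut-2-enyl)phenyl.

Step 1
Reactants: 1 vanillin; 2 2-methylbut-3-yn-2-ol
Product: 4 3-methoxy-4-(2-methylbut-3-yn-2-yloxy)benzaldehyde, via 2-methylbut-3-yn-2-yl trifluoroacetate 3 (not isolated)
Conditions: 2, (CF3CO)2O, DBU, MeCN, −5 °C; then 1, DBU, CuCl2·2H2O (cat.), MeCN, 0 °C
Reagents that add atoms: none
Why: Copper-catalysed propargylic etherification: trifluoroacetate 3 ionises through a copper acetylide and the phenoxide of 1 captures the tertiary carbon; acidic, electron-poor phenols such as 1 suit this reaction and the aldehyde is inert to DBU at 0 °C.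

Step 2
Reactants: 4 3-methoxy-4-(2-methylbut-3-yn-2-yloxy)benzaldehyde
Product: 5 3-methoxy-4-(2-methylbut-3-en-2-yloxy)benzaldehyde
Conditions: H2 (1 atm), Pd/CaCO3 poisoned with Pb(OAc)2 (Lindlar catalyst), quinoline, EtOAc, rt
Reagents that add atoms: none
Why: Lindlar semihydrogenation stops at the terminal alkene; the aldehyde and the aryl ether are untouched, and uptake is halted after one equivalent of hydrogen.

Step 3
Reactants: 5 3-methoxy-4-(2-methylbut-3-en-2-yloxy)benzaldehyde
Product: 6 4-hydroxy-3-methoxy-5-(3-methylbut-2-enyl)benzaldehyde
Conditions: PhNEt2, 120 °C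
Reagents that add atoms: none
Why: Aromatic Claisen rearrangement: the [3,3] shift delivers the allyl unit to C5, the only free ortho carbon, with allylic transposition, so the 1,1-dimethylallyl ether emerges as the linear prenyl group; tautomerisation restores the phenol and the amine solvent buffers acid that would cleave the tertiary ether.

Step 4
Reactants: 6 4-hydroxy-3-methoxy-5-(3-methylbut-2-enyl)benzaldehyde
Product: 7 3-methoxy-4-(methoxymethoxy)-5-(3-methylbut-2-enyl)benzaldehyde
Conditions: MOMCl, i-Pr2NEt, CH2Cl2, 0 °C to rt
Reagents that add atoms: chloromethyl methyl ether (MOMCl), COCCl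
Why: O-alkylation of the phenoxide with an α-chloro ether; the hindered but acidic phenol reacts readily and the acetal withstands the basic, fluoride and reducing conditions ahead.

Step 5
Reactants: 7 3-methoxy-4-(methoxymethoxy)-5-(3-methylbut-2-enyl)benzaldehyde; 8 (R)-2-hydroxy-1,2,2-triphenylethyl acetate ((R)-HYTRA)
Product: 10 (1R)-2-hydroxy-1,2,2-triphenylethyl (3R)-3-Ar-3-hydroxypropanoate, via dilithium alkoxide enolate of (R)-HYTRA 9 (not isolated)
Conditions: 8, LiN(i-Pr)2 (2.2 equiv), THF, −78 to 0 °C; then 7, THF/2-methylbutane, −125 °C; aq. NH4Cl
Reagents that add atoms: none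
Why: Acetate aldol addition of doubly deprotonated HYTRA: the lithium alkoxide of the triphenylglycol unit holds the enolate in an aggregate that shields one face, and the (R)-reagent is known to give (R)-β-hydroxy acid derivatives when the aldehyde residue outranks the CH2CO group, as Ar does; the carbinol centre (later C2) is thus set R, and because 10 is a diastereomer mixture the minor isomer can be removed by crystallisation.

Step 6
Reactants: 10 (1R)-2-hydroxy-1,2,2-triphenylethyl (3R)-3-Ar-3-hydroxypropanoate
Product: 11 (3R)-3-Ar-3-hydroxypropanoic acid
Conditions: KOH, MeOH/H2O, reflux; then aq. KHSO4 to pH 3, 0 °C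
Reagents that add atoms: potassium hydroxide, [K+].[OH-]
Why: Saponification of the hindered ester; the β-hydroxy carboxylate cannot undergo retro-aldol cleavage or dehydration because either would need a carboxylate dianion, the aryl acetal and olefin are base-stable, and brief cold acidification spares the acetal.

Step 7
Reactants: 11 (3R)-3-Ar-3-hydroxypropanoic acid
Product: 13 (3R)-3-Ar-3-(tert-butyldimethylsilyloxy)propanoic acid, via bis-silylated hydroxy acid 12 (not isolated)
Conditions: TBSCl (2.5 equiv), imidazole, DMF, rt; then K2CO3, MeOH/THF/H2O, rt; aq. citric acid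
Reagents that add atoms: tert-butyldimethylsilyl chloride (TBSCl), CC(C)(C)[Si](C)(C)Cl
Why: Silylation of both hydroxyl functions followed by selective hydrolysis of the far more labile silyl ester; a silyl chloride is used because silyl triflates with pyridine-type bases can cleave aryl methoxymethyl ethers.

Step 8
Reactants: 14 phloroglucinol
Product: 15 3,5-bis(methoxymethoxy)phenol
Conditions: MOMCl (2.0 equiv), i-Pr2NEt (2.2 equiv), DMF/CH2Cl2, 0 °C to rt
Reagents that add atoms: chloromethyl methyl ether (MOMCl), COCCl
Why: Statistical O-alkylation of three equivalent hydroxyls: two equivalents should give the bis-acetal as the main component beside mono- and tris-acetal, which differ strongly in polarity and are separable; the mono-acetal can be resubmitted.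

Step 9
Reactants: 15 3,5-bis(methoxymethoxy)phenol
Product: 16 2-bromo-3,5-bis(methoxymethoxy)phenol
Conditions: NBS (1.0 equiv), i-Pr2NH (10 mol %), CH2Cl2, −78 °C
Reagents that add atoms: N-bromosuccinimide (NBS), O=C1CCC(=O)N1Br
Why: Amine-catalysed ortho-bromination of a phenol: the N-bromoamine is delivered through a hydrogen bond to the free hydroxyl, directing bromine to the equivalent positions C2 and C6 and away from the more crowded C4 between the two acetal oxygens; one equivalent at low temperature limits dibromination.

Step 10
Reactants: 16 2-bromo-3,5-bis(methoxymethoxy)phenol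
Product: 19 3,5-bis(methoxymethoxy)-2-(trimethylsilyl)phenyl trifluoromethanesulfonate, via aryl trimethylsilyl ether 17 (not isolated), via lithium 2-silylphenoxide 18 (not isolated)
Conditions: HN(SiMe3)2, THF, reflux, then evaporation; n-BuLi, THF, −100 °C; Tf2O, −100 to −78 °C
Reagents that add atoms: hexamethyldisilazane, C[Si](C)(C)N[Si](C)(C)C; trifluoromethanesulfonic anhydride, O=S(=O)(OS(=O)(=O)C(F)(F)F)C(F)(F)F
Why: O-silylation, bromine–lithium exchange (faster at −100 °C than deprotonation next to the acetals), 1,3-shift of silicon from oxygen to the aryl anion (retro-Brook rearrangement) and O-sulfonylation of the phenoxide; this is the standard sequence from ortho-bromophenols to ortho-silylaryl triflates.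

Step 11
Reactants: 13 (3R)-3-Ar-3-(tert-butyldimethylsilyloxy)propanoic acid; 19 3,5-bis(methoxymethoxy)-2-(trimethylsilyl)phenyl trifluoromethanesulfonate
Product: 22 (3R)-3-Ar-3-(tert-butyldimethylsilyloxy)-1-[2-hydroxy-4,6-bis(methoxymethoxy)phenyl]propan-1-one, via cesium salt of the acid 20 (not isolated), via 3,5-bis(methoxymethoxy)benzyne 21 (not isolated)
Conditions: Cs2CO3 (0.5 equiv), MeOH, rt, then evaporation and toluene azeotrope; 19 (1.2 equiv, slow addition), CsF (3 equiv), THF, 65 °C; aq. NH4Cl
Reagents that add atoms: none
Why: Fluoride attacks the silicon of 19 and triflate leaves to give aryne 21, whose strained bond is polarised by the inductively withdrawing acetal oxygen on the neighbouring carbon. The carboxylate oxygen of 20 therefore adds to the aryne carbon remote from that oxygen, placing the aryl anion ortho to it and fixing oxygen at the future C8a and the anion at the future C4a. The ortho-(acyloxy)aryl anion attacks its own ester carbonyl through a four-membered alkoxide that opens at once to the ortho-acyl phenoxide; the net result is insertion of the aryne into the acyl–oxygen bond, forming C8a–O and C4a–C4. The closest known reactions are the fluoride-induced insertion of arynes into the C–O bond of carboxylic acids to give ortho-hydroxyaryl ketones and the anionic ortho-Fries rearrangement of ortho-metalated aryl esters. No ring remains closed and no stereocentre is made; the carbinol carbon is not α to the carbonyl and cannot epimerise. The selectivity that matters is acyl transfer against protonation of the aryl anion, which would stop at the aryl ester; it is secured by entering the acid as its preformed, dried cesium salt in THF, so that neither an O–H group nor an acidic solvent is present. The salt form also keeps the α-methylene non-acidic until the ketone exists, which with the moderate temperature guards the β-silyloxy group against elimination, and slow addition of a slight excess of 19 limits O-arylation of the product phenoxide. The secondary silyl ether, the aryl acetals and the prenyl olefin are inert to CsF in THF.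

Step 12
Reactants: 22 (3R)-3-Ar-3-(tert-butyldimethylsilyloxy)-1-[2-hydroxy-4,6-bis(methoxymethoxy)phenyl]propan-1-one
Product: 23 (3R)-3-Ar-3-hydroxy-1-[2-hydroxy-4,6-bis(methoxymethoxy)phenyl]propan-1-one
Conditions: HF·pyridine, pyridine, THF, 0 °C to rt
Reagents that add atoms: none
Why: Fluoride cleavage of the silyl ether under buffered, non-basic conditions, chosen because basic fluoride could trigger E1cB loss of the β-oxygen or retro-aldol cleavage; the acetals, the chelated phenol and the olefin are unaffected and the carbinol configuration is untouched.

Step 13
Reactants: 23 (3R)-3-Ar-3-hydroxy-1-[2-hydroxy-4,6-bis(methoxymethoxy)phenyl]propan-1-one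
Product: 24 (2S)-2-Ar-5,7-bis(methoxymethoxy)chroman-4-one
Conditions: PPh3, DIAD, toluene, −20 to 0 °C
Reagents that add atoms: none
Why: Intramolecular Mitsunobu etherification: the secondary alcohol becomes an alkoxyphosphonium ion and is displaced by the neighbouring phenol in a 6-exo-tet SN2 closure, so the R carbinol gives the 2S ring carbon by inversion; the non-polar solvent and low temperature disfavour ionisation, and the 4′-oxygen, held out of the ring plane by its two ortho neighbours, donates only weakly to the benzylic carbon.

Step 14
Reactants: 24 (2S)-2-Ar-5,7-bis(methoxymethoxy)chroman-4-one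
Product: 25 (2S)-5,7-dihydroxy-2-[4-hydroxy-3-methoxy-5-(3-methylbut-2-enyl)phenyl]chroman-4-one
Conditions: HCl (1 M in MeOH), 40 °C
Reagents that add atoms: none
Why: Acid-catalysed acetal exchange with methanol frees the three phenols; the flavanone stereocentre is stable to dilute acid (ring opening to the chalcone is a base process) and the mild temperature avoids acid-promoted addition of the 4′-hydroxyl to the prenyl olefin.

## Compound list

1 | vanillin | COc1cc(C=O)ccc1O | starting material
2 | 2-methylbut-3-yn-2-ol | CC(C)(O)C#C | starting material
3 | 2-methylbut-3-yn-2-yl trifluoroacetate | CC(C)(OC(=O)C(F)(F)F)C#C | intermediate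
4 | 3-methoxy-4-(2-methylbut-3-yn-2-yloxy)benzaldehyde | COc1cc(C=O)ccc1OC(C)(C)C#C | intermediate
5 | 3-methoxy-4-(2-methylbut-3-en-2-yloxy)benzaldehyde | COc1cc(C=O)ccc1OC(C)(C)C=C | intermediate
6 | 4-hydroxy-3-methoxy-5-(3-methylbut-2-enyl)benzaldehyde | COc1cc(C=O)cc(CC=C(C)C)c1O | intermediate
7 | 3-methoxy-4-(methoxymethoxy)-5-(3-methylbut-2-enyl)benzaldehyde | COc1cc(C=O)cc(CC=C(C)C)c1OCOC | intermediate
8 | (R)-2-hydroxy-1,2,2-triphenylethyl acetate, (R)-HYTRA | CC(=O)O[C@H](c1ccccc1)C(O)(c1ccccc1)c1ccccc1 | starting material
9 | dilithium alkoxide enolate of (R)-HYTRA | [Li+].[Li+].C=C([O-])O[C@H](c1ccccc1)C([O-])(c1ccccc1)c1ccccc1 | intermediate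
10 | (1R)-2-hydroxy-1,2,2-triphenylethyl (3R)-3-Ar-3-hydroxypropanoate | COc1cc([C@H](O)CC(=O)O[C@H](c2ccccc2)C(O)(c2ccccc2)c2ccccc2)cc(CC=C(C)C)c1OCOC | intermediate
11 | (3R)-3-Ar-3-hydroxypropanoic acid | COc1cc([C@H](O)CC(=O)O)cc(CC=C(C)C)c1OCOC | intermediate
12 | tert-butyldimethylsilyl (3R)-3-Ar-3-(tert-butyldimethylsilyloxy)propanoate | COc1cc([C@H](O[Si](C)(C)C(C)(C)C)CC(=O)O[Si](C)(C)C(C)(C)C)cc(CC=C(C)C)c1OCOC | intermediate
13 | (3R)-3-Ar-3-(tert-butyldimethylsilyloxy)propanoic acid | COc1cc([C@H](O[Si](C)(C)C(C)(C)C)CC(=O)O)cc(CC=C(C)C)c1OCOC | intermediate
14 | phloroglucinol | Oc1cc(O)cc(O)c1 | starting material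
15 | 3,5-bis(methoxymethoxy)phenol | COCOc1cc(O)cc(OCOC)c1 | intermediate
16 | 2-bromo-3,5-bis(methoxymethoxy)phenol | COCOc1cc(O)c(Br)c(OCOC)c1 | intermediate
17 | [2-bromo-3,5-bis(methoxymethoxy)phenoxy]trimethylsilane | COCOc1cc(O[Si](C)(C)C)c(Br)c(OCOC)c1 | intermediate
18 | lithium 3,5-bis(methoxymethoxy)-2-(trimethylsilyl)phenoxide | [Li+].COCOc1cc([O-])c([Si](C)(C)C)c(OCOC)c1 | intermediate
19 | 3,5-bis(methoxymethoxy)-2-(trimethylsilyl)phenyl trifluoromethanesulfonate | COCOc1cc(OCOC)c([Si](C)(C)C)c(OS(=O)(=O)C(F)(F)F)c1 | intermediate
20 | cesium (3R)-3-Ar-3-(tert-butyldimethylsilyloxy)propanoate | [Cs+].COc1cc([C@H](O[Si](C)(C)C(C)(C)C)CC(=O)[O-])cc(CC=C(C)C)c1OCOC | intermediate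
21 | 3,5-bis(methoxymethoxy)benzyne | COCOC1=CC(OCOC)=CC#C1 | intermediate
22 | (3R)-3-Ar-3-(tert-butyldimethylsilyloxy)-1-[2-hydroxy-4,6-bis(methoxymethoxy)phenyl]propan-1-one | COc1cc([C@H](O[Si](C)(C)C(C)(C)C)CC(=O)c2c(O)cc(OCOC)cc2OCOC)cc(CC=C(C)C)c1OCOC | intermediate
23 | (3R)-3-Ar-3-hydroxy-1-[2-hydroxy-4,6-bis(methoxymethoxy)phenyl]propan-1-one | COc1cc([C@H](O)CC(=O)c2c(O)cc(OCOC)cc2OCOC)cc(CC=C(C)C)c1OCOC | intermediate
24 | (2S)-2-Ar-5,7-bis(methoxymethoxy)chroman-4-one | COc1cc([C@@H]2CC(=O)c3c(OCOC)cc(OCOC)cc3O2)cc(CC=C(C)C)c1OCOC | intermediate
25 | (2S)-5,7-dihydroxy-2-[4-hydroxy-3-methoxy-5-(3-methylbut-2-enyl)phenyl]chroman-4-one | COc1cc([C@@H]2CC(=O)c3c(O)cc(O)cc3O2)cc(CC=C(C)C)c1O | target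

## Step count and least certain steps

Total: 14 steps. Longest linear sequence: 11 steps (steps 1–7 and 11–14, from 1); the aryne branch (steps 8–10) adds three.

**Step 11 (key step).** The aryl anion may be quenched before acyl transfer, which ends in O-arylation instead of insertion. It may also abstract a proton from the α-methylene, followed by β-elimination of silanolate. The product phenoxide may be O-arylated by excess aryne. All three are kinetic competitions at a short-lived anion; if conversion is slow the temperature can be raised in a sealed tube, the regime in which the reaction type is established.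
Fallback: it sets out from 13 and 16 and forms the same two bonds stepwise. Carbodiimide esterification (EDC·HCl, DMAP, CH2Cl2) gives 2-bromo-3,5-bis(methoxymethoxy)phenyl (3R)-3-Ar-3-(tert-butyldimethylsilyloxy)propanoate F1. Bromine–lithium exchange (n-BuLi, THF, −100 °C) then triggers the anionic ortho-Fries 1,3-acyl shift, and work-up returns to the route at 22.

**Step 13.** The activated benzylic alkoxyphosphonium may ionise, eroding the enantiomeric purity, or E1cB dehydration to the chalcone may be followed by unselective oxa-Michael closure. Both follow from a benzylic leaving group β to a ketone on an oxygenated ring.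
Fallback: it sets out from 22 and gives up stereospecific closure. DBU in THF eliminates silanol to (E)-1-[2-hydroxy-4,6-bis(methoxymethoxy)phenyl]-3-Ar-prop-2-en-1-one F2. NaOAc in EtOH at reflux closes it to racemic 2-Ar-5,7-bis(methoxymethoxy)chroman-4-one F3. Preparative chromatography on a chiral stationary phase separates the enantiomers and returns to the route at 24.

**Step 9.** Bromine may enter at C4 between the acetal oxygens, or a second bromine may be introduced, because all three ring positions are strongly activated.
Fallback: it sets out from 15 and uses directed metalation. ClCONEt2 and NaH give 3,5-bis(methoxymethoxy)phenyl N,N-diethylcarbamate F4. s-BuLi/TMEDA in THF at −78 °C, then Me3SiCl, should lithiate between the carbamate (the stronger director) and one acetal, giving 3,5-bis(methoxymethoxy)-2-(trimethylsilyl)phenyl N,N-diethylcarbamate F5. LiAlH4 cleaves the carbamate to 3,5-bis(methoxymethoxy)-2-(trimethylsilyl)phenol F6, and Tf2O/pyridine returns to the route at 19.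

**Step 5.** Facial discrimination by the dianion towards a hindered, electron-rich aldehyde may be insufficient, or conversion at −125 °C incomplete.
Fallback: it sets out from 7. Roskamp homologation (ethyl diazoacetate, SnCl2 cat., CH2Cl2) gives ethyl 3-Ar-3-oxopropanoate F7. Noyori–Ikariya transfer hydrogenation with RuCl(p-cymene)[(R,R)-TsDPEN] and HCO2H/Et3N, the catalyst enantiomer chosen by analogy with aryl methyl ketones, should give ethyl (3R)-3-Ar-3-hydroxypropanoate F8. LiOH in THF/H2O returns to the route at 11.

**Step 3.** The tertiary allyl aryl ether may fragment to the phenol and isoprene, an ionisation favoured by the electron-poor phenoxide leaving group, in competition with the sigmatropic shift.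
Fallback: it sets out from 1 and attaches the prenyl group by cross-coupling. Br2 in AcOH gives 3-bromo-4-hydroxy-5-methoxybenzaldehyde F9, and MOMCl/i-Pr2NEt gives 3-bromo-5-methoxy-4-(methoxymethoxy)benzaldehyde F10. Stille coupling with tributyl(3-methylbut-2-enyl)stannane and Pd(PPh3)4 (zerovalent palladium) in DMF returns to the route at 7.

## Further compounds

F1 | step 11 | 2-bromo-3,5-bis(methoxymethoxy)phenyl (3R)-3-Ar-3-(tert-butyldimethylsilyloxy)propanoate | COc1cc([C@H](O[Si](C)(C)C(C)(C)C)CC(=O)Oc2cc(OCOC)cc(OCOC)c2Br)cc(CC=C(C)C)c1OCOC
F2 | step 13 | (E)-1-[2-hydroxy-4,6-bis(methoxymethoxy)phenyl]-3-Ar-prop-2-en-1-one | COc1cc(/C=C/C(=O)c2c(O)cc(OCOC)cc2OCOC)cc(CC=C(C)C)c1OCOC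
F3 | step 13 | racemic 2-Ar-5,7-bis(methoxymethoxy)chroman-4-one | COc1cc(C2CC(=O)c3c(OCOC)cc(OCOC)cc3O2)cc(CC=C(C)C)c1OCOC
F4 | step 9 | 3,5-bis(methoxymethoxy)phenyl N,N-diethylcarbamate | CCN(CC)C(=O)Oc1cc(OCOC)cc(OCOC)c1
F5 | step 9 | 3,5-bis(methoxymethoxy)-2-(trimethylsilyl)phenyl N,N-diethylcarbamate | CCN(CC)C(=O)Oc1cc(OCOC)cc(OCOC)c1[Si](C)(C)C
F6 | step 9 | 3,5-bis(methoxymethoxy)-2-(trimethylsilyl)phenol | COCOc1cc(O)c([Si](C)(C)C)c(OCOC)c1
F7 | step 5 | ethyl 3-Ar-3-oxopropanoate | CCOC(=O)CC(=O)c1cc(OC)c(OCOC)c(CC=C(C)C)c1
F8 | step 5 | ethyl (3R)-3-Ar-3-hydroxypropanoate | COc1cc([C@H](O)CC(=O)OCC)cc(CC=C(C)C)c1OCOC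
F9 | step 3 | 3-bromo-4-hydroxy-5-methoxybenzaldehyde | COc1cc(C=O)cc(Br)c1O
F10 | step 3 | 3-bromo-5-methoxy-4-(methoxymethoxy)benzaldehyde | COc1cc(C=O)cc(Br)c1OCOC
A1 | alternative 1 | 5-(tert-butyldimethylsilyloxy)-3-methoxy-2-[1-(trimethylsilyloxy)ethenyl]cyclohex-2-en-1-one | C=C(O[Si](C)(C)C)C1=C(OC)CC(O[Si](C)(C)C(C)(C)C)CC1=O
A2 | alternative 1 | 4-(tert-butyldimethylsilyloxy)-3-methoxy-5-(3-methylbut-2-enyl)benzaldehyde | COc1cc(C=O)cc(CC=C(C)C)c1O[Si](C)(C)C(C)(C)C
A3 | alternative 1 | (2S)-7-(tert-butyldimethylsilyloxy)-2-[4-(tert-butyldimethylsilyloxy)-3-methoxy-5-(3-methylbut-2-enyl)phenyl]-2,3,7,8-tetrahydrochromene-4,5(6H)-dione (either C7 epimer) | COc1cc([C@@H]2CC(=O)C3=C(CC(O[Si](C)(C)C(C)(C)C)CC3=O)O2)cc(CC=C(C)C)c1O[Si](C)(C)C(C)(C)C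
A4 | alternative 2 | 2-iodo-3,5-bis(methoxymethoxy)phenol | COCOc1cc(O)c(I)c(OCOC)c1
A5 | alternative 2 | 5-ethynyl-1-methoxy-2-(methoxymethoxy)-3-(3-methylbut-2-enyl)benzene | COc1cc(C#C)cc(CC=C(C)C)c1OCOC
A6 | alternative 2 | 5,7-bis(methoxymethoxy)-2-[3-methoxy-4-(methoxymethoxy)-5-(3-methylbut-2-enyl)phenyl]chromen-4-one | COc1cc(-c2cc(=O)c3c(OCOC)cc(OCOC)cc3o2)cc(CC=C(C)C)c1OCOC
A7 | alternative 3 | 5,7-bis(tert-butyldimethylsilyloxy)-2-[4-(tert-butyldimethylsilyloxy)-3-methoxy-5-(3-methylbut-2-enyl)phenyl]-4-methylidene-4H-1,3-benzodioxine | COc1cc(C2OC(=C)c3c(O[Si](C)(C)C(C)(C)C)cc(O[Si](C)(C)C(C)(C)C)cc3O2)cc(CC=C(C)C)c1O[Si](C)(C)C(C)(C)C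
A8 | alternative 3 | (2S)-5,7-bis(tert-butyldimethylsilyloxy)-2-[4-(tert-butyldimethylsilyloxy)-3-methoxy-5-(3-methylbut-2-enyl)phenyl]chroman-4-one | COc1cc([C@@H]2CC(=O)c3c(O[Si](C)(C)C(C)(C)C)cc(O[Si](C)(C)C(C)(C)C)cc3O2)cc(CC=C(C)C)c1O[Si](C)(C)C(C)(C)C
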